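**Strategy**

Prostanoid numbering is used (C1 ester carbon, C8–C12 ring, C9 carbonyl). The cyclopentenone is opened at C9–C10, the bond between the carbonyl carbon and the α-vinyl carbon. This exposes a hidden symmetry at the quaternary ring carbon C12: its two CH2 arms, ring C8–C9 and chain C13–C14, are both acetaldehyde units once C14=C15 is assigned to a Wittig reaction. The precursor is thus an achiral 3-ethynyl-3-silyloxypentanedial. [Rh(Tol-BINAP)]BF4 adds one of the two enantiotopic formyl C–H bonds across the ethynyl group (C10≡C11); in one operation the ring closes at C9–C10, the enone forms, C12 becomes stereogenic and one formyl group remains for the C13–C20 chain.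

Key step: step 5

The ligand enantiomer in step 5 is the one found to favour cyclisation of the formyl arm that gives the (R)-configured ring carbon of 9.

Remark: the ring carbon C12 has the same spatial arrangement from 9 to the target; its descriptor changes from R (9, 14) to S (21 onward) only because C8 gains priority once it is substituted.

**Route**

Step 1
Reactants: 1 ethyl 3-(trimethylsilyl)prop-2-ynoate; 2 allylmagnesium bromide
Product: 4 4-[(trimethylsilyl)ethynyl]hepta-1,6-dien-4-ol, via allyl alkynyl ketone 3 (not isolated)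
Conditions: CH2=CHCH2MgBr (2.3 equiv in all), Et2O/THF, −78 → 0 °C; aq. NH4Cl
Reagents that add atoms: allylmagnesium bromide (second equivalent), C=CC[Mg]Br
Why: Double Grignard 1,2-addition, in which the first equivalent of 2 displaces ethoxide to give ketone 3 and this more electrophilic ketone takes up the second equivalent at once, should give the symmetric tertiary carbinol, the C-silyl group blocking the acidic alkyne terminus.

Step 2
Reactants: 4 4-[(trimethylsilyl)ethynyl]hepta-1,6-dien-4-ol
Product: 5 4-ethynylhepta-1,6-dien-4-ol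
Conditions: K2CO3 (cat.), MeOH, rt
Reagents that add atoms: none
Why: Methanolysis of the alkynyl C–Si bond (protodesilylation) is specific for sp-bound silicon and should leave the alkenes and the tertiary alcohol untouched.

Step 3
Reactants: 5 4-ethynylhepta-1,6-dien-4-ol
Product: 6 [(4-ethynylhepta-1,6-dien-4-yl)oxy]triethylsilane
Conditions: Et3SiOTf, 2,6-lutidine, CH2Cl2, −78 → 0 °C
Reagents that add atoms: triethylsilyl trifluoromethanesulfonate, CC[Si](CC)(CC)OS(=O)(=O)C(F)(F)F
Why: Silyl triflate silylation of a hindered tertiary alcohol; the triethylsilyl ether stands in for the 3-alkoxy group of known hydroacylation substrates, tolerates ylide and amide bases and is removable with fluoride.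

Step 4
Reactants: 6 [(4-ethynylhepta-1,6-dien-4-yl)oxy]triethylsilane
Product: 8 3-ethynyl-3-(triethylsilyloxy)pentanedial, via bis-ozonide 7 (not isolated)
Conditions: O3, CH2Cl2, −78 °C (Sudan Red 7B end point); PPh3, −78 °C → rt
Reagents that add atoms: ozone, [O-][O+]=O
Why: Ozonolysis with reductive work-up; monosubstituted alkenes react with ozone far faster than a terminal alkyne, so titration to the indicator end point should cleave both allyl groups and spare the C≡C bond.

Step 5
Reactants: 8 3-ethynyl-3-(triethylsilyloxy)pentanedial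
Product: 9 (4R)-4-(2-oxoethyl)-4-(triethylsilyloxy)cyclopent-2-en-1-one
Conditions: [Rh(Tol-BINAP)]BF4 (10 mol %, from [Rh(nbd)(Tol-BINAP)]BF4 and H2; enantiomer giving the R enone), CH2Cl2, rt
Reagents that add atoms: none
Why: Intramolecular alkyne hydroacylation of a 4-alkynal catalysed by cationic monovalent rhodium: the metal inserts into one formyl C–H bond to give an acyl trivalent rhodium hydride, the hydride is delivered to the inner alkyne carbon C11 in a net trans addition, and the six-membered acyl(vinyl)rhodacycle reductively eliminates to make the C9–C10 bond. The closest known reaction type is the enantioselective cyclisation of 3-alkoxy-4-alkynals to 4-alkoxycyclopent-2-enones with the same rhodium/Tol-BINAP cation, used for kinetic resolution and for group-selective desymmetrisation; here the groups to be told apart are two formyl arms and the alkyne is terminal, which is the untested part. The single ring closes in a formally 5-endo-dig mode (C9 onto the distal alkyne carbon C10), possible only because the hydrometalation is trans. The only new stereocentre, C12, is controlled by the catalyst: the C2-symmetric bisphosphine makes cyclisation of the pro-R and pro-S CH2CHO arms diastereomeric, with the ether oxygen on C12 available as a second binding point as in the 3-alkoxy precedents. The step needs enantiotopic-group selectivity, cyclopentenone over alkylidenecyclobutanone formation (cis addition) and survival of the second formyl group; the substrate secures these by its mirror symmetry with a single alkyne, so that no second cyclisation can follow, and by offering the remaining formyl group only an electron-poor, geometrically unsuitable enone. Decarbonylation is the expected competing process and should be held back by room temperature and the chelating ligand.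

Step 6
Reactants: 10 (Z)-hex-3-en-1-ol
Product: 11 (Z)-1-bromohex-3-ene
Conditions: CBr4, PPh3, CH2Cl2, 0 °C
Reagents that add atoms: carbon tetrabromide, BrC(Br)(Br)Br
Why: Appel reaction; SN2 displacement of the oxyphosphonium intermediate at the primary carbon should leave the remote Z alkene unchanged.

Step 7
Reactants: 11 (Z)-1-bromohex-3-ene
Product: 12 [(Z)-hex-3-en-1-yl]triphenylphosphonium bromide
Conditions: PPh3, MeCN, reflux
Reagents that add atoms: triphenylphosphine, c1ccc(cc1)P(c1ccccc1)c1ccccc1
Why: SN2 quaternisation of the phosphine by the primary bromide gives the Wittig salt.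

Step 8
Reactants: 9 (4R)-4-(2-oxoethyl)-4-(triethylsilyloxy)cyclopent-2-en-1-one; 12 [(Z)-hex-3-en-1-yl]triphenylphosphonium bromide
Product: 14 (4R)-4-[(2Z,5Z)-octa-2,5-dien-1-yl]-4-(triethylsilyloxy)cyclopent-2-en-1-one, via phosphorus ylide 13 (not isolated)
Conditions: 12, NaN(SiMe3)2 (1.0 equiv), THF, −78 → 0 °C; then 9, −78 → −20 °C
Reagents that add atoms: none
Why: Wittig olefination with a non-stabilised, lithium-free ylide under kinetic control should give the Z alkene (C14=C15) through the cis-oxaphosphetane; the aldehyde reacts at −78 °C far faster than the ring ketone and C12 is not involved.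

Step 9
Reactants: 15 methyl 4-chloro-4-oxobutanoate; 16 3,3-diethoxyprop-1-yne
Product: 17 methyl 7,7-diethoxy-4-oxohept-5-ynoate
Conditions: PdCl2(PPh3)2 (2 mol %), CuI (4 mol %), Et3N (1.1 equiv), THF, rt
Reagents that add atoms: none
Why: Acyl Sonogashira coupling; the copper acetylide transmetalates to the acylpalladium chloride formed by oxidative addition of the acid chloride to zerovalent palladium, and reductive elimination gives the ynone without over-addition.

Step 10
Reactants: 17 methyl 7,7-diethoxy-4-oxohept-5-ynoate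
Product: 18 methyl (4R)-7,7-diethoxy-4-hydroxyhept-5-ynoate
Conditions: Ru[(R,R)-TsNCH(Ph)CH(Ph)NH](p-cymene) (1 mol %), iPrOH, rt; crude product used at once
Reagents that add atoms: none
Why: Noyori asymmetric transfer hydrogenation of an alkynyl ketone; the (R,R)-catalyst should deliver hydride to the face that places the alkynyl group beside the arene ligand, giving the (R)-propargylic alcohol under base-free conditions that spare the acetal and the ester.

Step 11
Reactants: 18 methyl (4R)-7,7-diethoxy-4-hydroxyhept-5-ynoate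
Product: 19 methyl (4R)-4-acetoxy-7,7-diethoxyhept-5-ynoate
Conditions: Ac2O, pyridine, DMAP (cat.), CH2Cl2, 0 °C
Reagents that add atoms: acetic anhydride, CC(=O)OC(C)=O
Why: DMAP-catalysed acetylation reacts only at the O–H bond (retention at C4) and forestalls lactonisation of the γ-hydroxy ester.

Step 12
Reactants: 19 methyl (4R)-4-acetoxy-7,7-diethoxyhept-5-ynoate
Product: 20 methyl (4R)-4-acetoxy-7-oxohept-5-ynoate
Conditions: HCO2H/H2O (4:1), rt; used without storage
Reagents that add atoms: water, O
Why: Acid-catalysed acetal hydrolysis; aqueous formic acid cleaves propargylic diethyl acetals while the methyl ester, the acetate and C4 should remain untouched.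

Step 13
Reactants: 14 (4R)-4-[(2Z,5Z)-octa-2,5-dien-1-yl]-4-(triethylsilyloxy)cyclopent-2-en-1-one; 20 methyl (4R)-4-acetoxy-7-oxohept-5-ynoate
Product: 22 methyl (4R)-4-acetoxy-7-hydroxy-7-[(5S)-5-[(2Z,5Z)-octa-2,5-dien-1-yl]-2-oxo-5-(triethylsilyloxy)cyclopent-3-en-1-yl]hept-5-ynoate (epimer mixture at C7 and C8), via lithium dienolate 21 (not isolated)
Conditions: LiN(iPr)2 (1.05 equiv), THF, −78 °C; then 20, −78 °C; AcOH, −78 °C
Reagents that add atoms: none
Why: Directed aldol addition; the amide base removes the only enolisable protons (ring CH2, C8) and the cross-conjugated dienolate should add 1,2 to the very electrophilic ynal at −78 °C faster than it loses the β-silyloxy group, the new centres at C7 and C8 being left uncontrolled because the next step destroys both.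

Step 14
Reactants: 22 aldol adduct (epimer mixture)
Product: 24 methyl (4R,7E)-4-acetoxy-7-[(5S)-5-[(2Z,5Z)-octa-2,5-dien-1-yl]-2-oxo-5-(triethylsilyloxy)cyclopent-3-en-1-ylidene]hept-5-ynoate, via mesylate 23 (not isolated)
Conditions: MsCl, Et3N (excess), CH2Cl2, −20 → 20 °C; chromatography
Reagents that add atoms: none
Why: Mesylation followed by E1cB elimination converges both aldol epimers on the exocyclic enone; the E isomer (slim alkynyl group beside C12, vinylic hydrogen beside the carbonyl oxygen) should be favoured, any Z isomer is separated, and the mild amine base is chosen to spare the acidic C4–H.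

Step 15
Reactants: 24 silyl ether
Product: 25 methyl (4R,7E)-4-acetoxy-7-[(5S)-5-hydroxy-5-[(2Z,5Z)-octa-2,5-dien-1-yl]-2-oxocyclopent-3-en-1-ylidene]hept-5-ynoate
Conditions: HF·pyridine, pyridine/THF, 0 °C
Reagents that add atoms: none
Why: Fluoride-driven cleavage of the tertiary triethylsilyl ether under buffered conditions should leave both esters, the propargylic acetate and the dienone intact.

Step 16
Reactants: 25 tertiary alcohol
Product: 26 methyl (4R,7E)-4-acetoxy-7-[(5S)-5-acetoxy-5-[(2Z,5Z)-octa-2,5-dien-1-yl]-2-oxocyclopent-3-en-1-ylidene]hept-5-ynoate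
Conditions: Ac2O, DMAP, Et3N, CH2Cl2, rt
Reagents that add atoms: acetic anhydride, CC(=O)OC(C)=O
Why: DMAP-catalysed acetylation of the tertiary alcohol touches only the O–H bond, so C12 keeps its configuration.

Step 17
Reactants: 26 5,6-didehydro diacetate
Product: 27 methyl (4R,5Z,7E)-4-acetoxy-7-[(5S)-5-acetoxy-5-[(2Z,5Z)-octa-2,5-dien-1-yl]-2-oxocyclopent-3-en-1-ylidene]hept-5-enoate (target)
Conditions: H2 (1 atm), Pd/CaCO3 poisoned with Pb(OAc)2, quinoline, EtOAc, rt, stopped after one equivalent of H2; light excluded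
Reagents that add atoms: none
Why: Lindlar semi-hydrogenation; syn delivery of H2 to the alkyne, which binds the poisoned surface more strongly than the isolated Z alkenes or the enone, should give the (5Z)-alkene, with quinoline suppressing over-reduction and Z/E isomerisation.

**Compound list**

1 | ethyl 3-(trimethylsilyl)prop-2-ynoate | CCOC(=O)C#C[Si](C)(C)C | starting material
2 | allylmagnesium bromide | C=CC[Mg]Br | starting material
3 | 1-(trimethylsilyl)hex-5-en-1-yn-3-one (not isolated) | C=CCC(=O)C#C[Si](C)(C)C | intermediate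
4 | 4-[(trimethylsilyl)ethynyl]hepta-1,6-dien-4-ol | C=CCC(O)(CC=C)C#C[Si](C)(C)C | intermediate
5 | 4-ethynylhepta-1,6-dien-4-ol | C=CCC(O)(CC=C)C#C | intermediate
6 | [(4-ethynylhepta-1,6-dien-4-yl)oxy]triethylsilane | C=CCC(O[Si](CC)(CC)CC)(CC=C)C#C | intermediate
7 | 3,3'-[2-ethynyl-2-(triethylsilyloxy)propane-1,3-diyl]bis(1,2,4-trioxolane) (bis-ozonide, not isolated) | C#CC(O[Si](CC)(CC)CC)(CC1OCOO1)CC1OCOO1 | intermediate
8 | 3-ethynyl-3-(triethylsilyloxy)pentanedial | O=CCC(O[Si](CC)(CC)CC)(C#C)CC=O | intermediate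
9 | (4R)-4-(2-oxoethyl)-4-(triethylsilyloxy)cyclopent-2-en-1-one | O=CC[C@]1(O[Si](CC)(CC)CC)C=CC(=O)C1 | intermediate
10 | (Z)-hex-3-en-1-ol | CC/C=C\CCO | starting material
11 | (Z)-1-bromohex-3-ene | CC/C=C\CCBr | intermediate
12 | [(Z)-hex-3-en-1-yl]triphenylphosphonium bromide | CC/C=C\CC[P+](c1ccccc1)(c1ccccc1)c1ccccc1.[Br-] | intermediate
13 | [(Z)-hex-3-en-1-ylidene]triphenylphosphorane (ylide, not isolated) | CC/C=C\CC=P(c1ccccc1)(c1ccccc1)c1ccccc1 | intermediate
14 | (4R)-4-[(2Z,5Z)-octa-2,5-dien-1-yl]-4-(triethylsilyloxy)cyclopent-2-en-1-one | CC/C=C\C/C=C\C[C@]1(O[Si](CC)(CC)CC)C=CC(=O)C1 | intermediate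
15 | methyl 4-chloro-4-oxobutanoate | COC(=O)CCC(Cl)=O | starting material
16 | 3,3-diethoxyprop-1-yne | C#CC(OCC)OCC | starting material
17 | methyl 7,7-diethoxy-4-oxohept-5-ynoate | COC(=O)CCC(=O)C#CC(OCC)OCC | intermediate
18 | methyl (4R)-7,7-diethoxy-4-hydroxyhept-5-ynoate | CCOC(OCC)C#C[C@@H](CCC(=O)OC)O | intermediate
19 | methyl (4R)-4-acetoxy-7,7-diethoxyhept-5-ynoate | CCOC(OCC)C#C[C@@H](CCC(=O)OC)OC(C)=O | intermediate
20 | methyl (4R)-4-acetoxy-7-oxohept-5-ynoate | O=CC#C[C@@H](CCC(=O)OC)OC(C)=O | intermediate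
21 | lithium (3S)-3-[(2Z,5Z)-octa-2,5-dien-1-yl]-3-(triethylsilyloxy)cyclopenta-1,4-dien-1-olate (not isolated) | CC/C=C\C/C=C\C[C@]1(O[Si](CC)(CC)CC)C=CC(O[Li])=C1 | intermediate
22 | methyl (4R)-4-acetoxy-7-hydroxy-7-[(5S)-5-[(2Z,5Z)-octa-2,5-dien-1-yl]-2-oxo-5-(triethylsilyloxy)cyclopent-3-en-1-yl]hept-5-ynoate (epimer mixture at C7 and C8) | CC/C=C\C/C=C\C[C@]1(O[Si](CC)(CC)CC)C=CC(=O)C1C(O)C#C[C@@H](CCC(=O)OC)OC(C)=O | intermediate
23 | methanesulfonate of 22 (not isolated) | CC/C=C\C/C=C\C[C@]1(O[Si](CC)(CC)CC)C=CC(=O)C1C(OS(C)(=O)=O)C#C[C@@H](CCC(=O)OC)OC(C)=O | intermediate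
24 | methyl (4R,7E)-4-acetoxy-7-[(5S)-5-[(2Z,5Z)-octa-2,5-dien-1-yl]-2-oxo-5-(triethylsilyloxy)cyclopent-3-en-1-ylidene]hept-5-ynoate | CC/C=C\C/C=C\C[C@]1(O[Si](CC)(CC)CC)C=CC(=O)/C1=C/C#C[C@@H](CCC(=O)OC)OC(C)=O | intermediate
25 | methyl (4R,7E)-4-acetoxy-7-[(5S)-5-hydroxy-5-[(2Z,5Z)-octa-2,5-dien-1-yl]-2-oxocyclopent-3-en-1-ylidene]hept-5-ynoate | CC/C=C\C/C=C\C[C@]1(O)C=CC(=O)/C1=C/C#C[C@@H](CCC(=O)OC)OC(C)=O | intermediate
26 | methyl (4R,7E)-4-acetoxy-7-[(5S)-5-acetoxy-5-[(2Z,5Z)-octa-2,5-dien-1-yl]-2-oxocyclopent-3-en-1-ylidene]hept-5-ynoate | CC/C=C\C/C=C\C[C@]1(OC(C)=O)C=CC(=O)/C1=C/C#C[C@@H](CCC(=O)OC)OC(C)=O | intermediate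
27 | methyl (4R,5Z,7E)-4-acetoxy-7-[(5S)-5-acetoxy-5-[(2Z,5Z)-octa-2,5-dien-1-yl]-2-oxocyclopent-3-en-1-ylidene]hept-5-enoate | CC/C=C\C/C=C\C[C@]1(OC(C)=O)C=CC(=O)/C1=C/C=C\[C@@H](CCC(=O)OC)OC(C)=O | target

**Step count and risks**

Total step count: 17. Longest linear sequence: 11 steps (1, 2, 3, 4, 5, 8, 13, 14, 15, 16, 17).

Steps most likely to fail:

1. Step 5. The catalyst may discriminate poorly between the two enantiotopic formyl arms, or may be drained by decarbonylation through the spectator formyl group. The fallback sets out from dialdehyde 8 and comes back at 14. Compound 8 is treated with one equivalent of ylide 13 (from 12 and NaN(SiMe3)2, THF, −78 °C) and the mono-olefin is separated as racemic (5Z,8Z)-3-ethynyl-3-(triethylsilyloxy)undeca-5,8-dienal F1. F1 is then submitted to the established kinetic resolution of racemic 3-oxygenated 4-alkynals with [Rh(Tol-BINAP)]BF4 of the appropriate handedness in CH2Cl2, stopped near half conversion, so that the fast-reacting enantiomer cyclises to 14 and the slow one is left behind. The stereochemical task thereby changes from group selection within one molecule to enantiomer selection between molecules that carry a single formyl group; the C9–C10 ring closure is kept.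

2. Step 17. The late semi-hydrogenation may over-reduce the skipped Z alkenes or the ring enone, or the new Z diene may isomerise on the palladium surface. The fallback sets out from 19 and comes back at 27; it moves the reduction to the small fragment, before any polyene exists. Compound 19 is semi-hydrogenated (H2, Pd/CaCO3 poisoned with Pb(OAc)2, quinoline) to methyl (4R,5Z)-4-acetoxy-7,7-diethoxyhept-5-enoate F2, and the acetal is hydrolysed under mild conditions (wet SiO2, oxalic acid, CH2Cl2, 0 °C) to methyl (4R,5Z)-4-acetoxy-7-oxohept-5-enoate F3. F3 is added at −78 °C to lithium dienolate 21 (from 14) to give methyl (4R,5Z)-4-acetoxy-7-hydroxy-7-[(5S)-5-[(2Z,5Z)-octa-2,5-dien-1-yl]-2-oxo-5-(triethylsilyloxy)cyclopent-3-en-1-yl]hept-5-enoate F4. MsCl/Et3N converts F4 via its methanesulfonate F5 into methyl (4R,5Z,7E)-4-acetoxy-7-[(5S)-5-[(2Z,5Z)-octa-2,5-dien-1-yl]-2-oxo-5-(triethylsilyloxy)cyclopent-3-en-1-ylidene]hept-5-enoate F6. HF·pyridine then gives methyl (4R,5Z,7E)-4-acetoxy-7-[(5S)-5-hydroxy-5-[(2Z,5Z)-octa-2,5-dien-1-yl]-2-oxocyclopent-3-en-1-ylidene]hept-5-enoate F7, and Ac2O/DMAP gives 27.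

3. Step 13. The basic dienolate may abstract the acidic C4 proton of the ynal, attack its acetate, or lose the β-silyloxy group before the C7–C8 bond forms. The fallback sets out from 14 and comes back at 22; it replaces the basic enolate by a Lewis-acid-mediated Mukaiyama aldol addition. Compound 14 is converted with Me3SiOTf/Et3N (CH2Cl2, 0 °C) into triethyl{[(1S)-1-[(2Z,5Z)-octa-2,5-dien-1-yl]-4-(trimethylsilyloxy)cyclopenta-2,4-dien-1-yl]oxy}silane F8, which is combined with ynal 20 and BF3·OEt2 in CH2Cl2 at −78 °C; aqueous work-up gives 22.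

**Further compounds**

F1 | step 5 | rac-(5Z,8Z)-3-ethynyl-3-(triethylsilyloxy)undeca-5,8-dienal | CC/C=C\C/C=C\CC(O[Si](CC)(CC)CC)(C#C)CC=O
F2 | step 17 | methyl (4R,5Z)-4-acetoxy-7,7-diethoxyhept-5-enoate | CCOC(OCC)/C=C\[C@@H](CCC(=O)OC)OC(C)=O
F3 | step 17 | methyl (4R,5Z)-4-acetoxy-7-oxohept-5-enoate | O=C/C=C\[C@@H](CCC(=O)OC)OC(C)=O
F4 | step 17 | methyl (4R,5Z)-4-acetoxy-7-hydroxy-7-[(5S)-5-[(2Z,5Z)-octa-2,5-dien-1-yl]-2-oxo-5-(triethylsilyloxy)cyclopent-3-en-1-yl]hept-5-enoate | CC/C=C\C/C=C\C[C@]1(O[Si](CC)(CC)CC)C=CC(=O)C1C(O)/C=C\[C@@H](CCC(=O)OC)OC(C)=O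
F5 | step 17 | methanesulfonate of F4 | CC/C=C\C/C=C\C[C@]1(O[Si](CC)(CC)CC)C=CC(=O)C1C(OS(C)(=O)=O)/C=C\[C@@H](CCC(=O)OC)OC(C)=O
F6 | step 17 | methyl (4R,5Z,7E)-4-acetoxy-7-[(5S)-5-[(2Z,5Z)-octa-2,5-dien-1-yl]-2-oxo-5-(triethylsilyloxy)cyclopent-3-en-1-ylidene]hept-5-enoate | CC/C=C\C/C=C\C[C@]1(O[Si](CC)(CC)CC)C=CC(=O)/C1=C/C=C\[C@@H](CCC(=O)OC)OC(C)=O
F7 | step 17 | methyl (4R,5Z,7E)-4-acetoxy-7-[(5S)-5-hydroxy-5-[(2Z,5Z)-octa-2,5-dien-1-yl]-2-oxocyclopent-3-en-1-ylidene]hept-5-enoate | CC/C=C\C/C=C\C[C@]1(O)C=CC(=O)/C1=C/C=C\[C@@H](CCC(=O)OC)OC(C)=O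
F8 | step 13 | triethyl{[(1S)-1-[(2Z,5Z)-octa-2,5-dien-1-yl]-4-(trimethylsilyloxy)cyclopenta-2,4-dien-1-yl]oxy}silane | CC/C=C\C/C=C\C[C@]1(O[Si](CC)(CC)CC)C=CC(O[Si](C)(C)C)=C1
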